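**Plan**

- Side-chain carbons are numbered C1′–C33′ from chromene C2. The retrosynthesis cuts C14′–C15′ first (sp3–sp2, fragment union), then the pyran ring at C3=C4 (ring-closing metathesis) and at O1–C2 (asymmetric allylic etherification).
- Enabling feature: C14′ is homoallylic to C11′=C12′, so it can be the CH2 end of a C13′=C14′ vinyl group that anti-Markovnikov hydroboration turns into the nucleophile. C15′ is the unsubstituted end of the (E)-C15′=C16′(CH3) unit, the retron of syn-methylalumination of a terminal alkyne.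
- Both halves come from all-E geranylgeraniol. Left half: bromide, propargylation, carboalumination/iodination to a C24 (E)-alkenyl iodide. Right half: methyl carbonate, terminal allylic oxidation to the C16 enal.
- Forward order: aryl ether O1–C2 (sets C2), then the pyran ring, then the terminal diene, then chain union by hydroboration/B-alkyl Suzuki–Miyaura coupling, then desilylation.
- Stereochemistry: C2 (R) from ligand control in the palladium-catalysed O-allylation. Most (E)-olefins come from geranylgeraniol, and C15′=C16′ from syn-carbometallation with retention in the coupling.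

Key step: step 12

Assumption: the (R,R)-enantiomer of the DACH-phenyl Trost ligand is taken to give the (14R)-ether 16 from the (2E)-carbonate; the sense is checked on the first run and the (S,S)-ligand is used instead if it is opposite.

**Route**

Step 1
Reactants: 1 (2E,6E,10E)-geranylgeraniol
Product: 2 (2E,6E,10E)-geranylgeranyl bromide
Conditions: PBr3 (0.4 equiv), Et2O, −10 °C; used crude
Reagents that add atoms: phosphorus tribromide, BrP(Br)Br
Why: Bromination of the primary allylic alcohol through its phosphite ester (PBr3 bromination, SN2) at low temperature should keep the (2E) geometry and avoid allylic transposition.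

Step 2
Reactants: 2 (2E,6E,10E)-geranylgeranyl bromide; 3 1-(trimethylsilyl)propyne
Product: 6 (5E,9E,13E)-6,10,14,18-tetramethylnonadeca-5,9,13,17-tetraen-1-yne, via 3-lithio-1-(trimethylsilyl)propyne 4 (not isolated), via C-silylated tetraenyne 5 (not isolated)
Conditions: 3, n-BuLi, THF, −40 °C; then 2, −40 °C → rt; then K2CO3 (0.2 equiv), MeOH, rt
Reagents that add atoms: n-butyllithium, [Li]CCCC (its lithium stays only in intermediate 4)
Why: Propargylic lithiation of the silyl-blocked propyne, SN2 alkylation by the primary allylic bromide and methanolysis of the C–Si bond (alkylation of a propargyl anion equivalent, protodesilylation) should give the 1,5-enyne with the three olefins untouched.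

Step 3
Reactants: 6 (5E,9E,13E)-6,10,14,18-tetramethylnonadeca-5,9,13,17-tetraen-1-yne
Product: 8 (1E,5E,9E,13E)-1-iodo-2,6,10,14,18-pentamethylnonadeca-1,5,9,13,17-pentaene, via alkenyldimethylalane 7 (not isolated)
Conditions: Me3Al (2.5 equiv), Cp2ZrCl2 (0.25 equiv), CH2Cl2, 0 °C → rt; then I2, THF, −30 → 0 °C
Reagents that add atoms: trimethylaluminium, C[Al](C)C; iodine, II
Why: Zirconium-catalysed syn-methylalumination of the terminal alkyne (Negishi carboalumination) puts CH3 on C2 and aluminium on C1 on the same face, and iodinolysis with retention should give the (1E)-iodide, the trisubstituted olefins being inert to carbometallation.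

Step 4
Reactants: 9 2,3-dimethylhydroquinone
Product: 10 2,3-dimethyl-4-(triisopropylsilyloxy)phenol
Conditions: TIPSCl (1.0 equiv), imidazole, DMF, 0 °C → rt; chromatography
Reagents that add atoms: triisopropylsilyl chloride, CC(C)[Si](Cl)(C(C)C)C(C)C
Why: Statistical monosilylation of the symmetric diol can give only one mono-ether, which should be separable from diol and bis-ether.

Step 5
Reactants: 10 2,3-dimethyl-4-(triisopropylsilyloxy)phenol
Product: 11 2-hydroxy-3,4-dimethyl-5-(triisopropylsilyloxy)benzaldehyde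
Conditions: MgCl2, Et3N, (CH2O)n, MeCN, reflux
Reagents that add atoms: paraformaldehyde (as formaldehyde), C=O
Why: Magnesium phenoxide-directed ortho-formylation (Casnati–Skattebøl reaction) can occur only at the single free position ortho to the hydroxyl, and the bulky aryl silyl ether should survive the amine base.

Step 6
Reactants: 11 2-hydroxy-3,4-dimethyl-5-(triisopropylsilyloxy)benzaldehyde
Product: 12 6-ethenyl-2,3-dimethyl-4-(triisopropylsilyloxy)phenol
Conditions: Ph3PCH3Br (2.5 equiv), KOtBu (2.5 equiv), THF, 0 °C → rt; product kept cold and used promptly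
Reagents that add atoms: methyltriphenylphosphonium bromide, C[P+](c1ccccc1)(c1ccccc1)c1ccccc1.[Br-]
Why: Wittig methylenation of the salicylaldehyde with excess ylide (one equivalent is spent on the phenol) should give the 2-vinylphenol.

Step 7
Reactants: 1 (2E,6E,10E)-geranylgeraniol
Product: 13 (2E,6E,10E)-geranylgeranyl methyl carbonate
Conditions: ClCO2Me, pyridine, CH2Cl2, 0 °C
Reagents that add atoms: methyl chloroformate, COC(=O)Cl
Why: Acylation of the primary allylic alcohol gives the ionisable allylic carbonate needed in step 9.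

Step 8
Reactants: 13 (2E,6E,10E)-geranylgeranyl methyl carbonate
Product: 15 methyl (2E,6E,10E,14E)-3,7,11,15-tetramethyl-16-oxohexadeca-2,6,10,14-tetraen-1-yl carbonate, via 16-hydroxy carbonate 14 (not isolated)
Conditions: SeO2 (0.2 equiv), t-BuOOH (70% aq.), salicylic acid (0.1 equiv), CH2Cl2, rt; filter, concentrate; then MnO2, CH2Cl2, rt
Reagents that add atoms: selenium dioxide, O=[Se]=O (catalytic oxygen carrier); tert-butyl hydroperoxide, CC(C)(C)OO
Why: SeO2 allylic oxidation (ene reaction, then [2,3]-sigmatropic shift) should favour the (E)-methyl of the terminal isopropylidene group, the most accessible olefin, and MnO2 converges alcohol 14 and any aldehyde to the (E)-enal without touching the carbonate.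

Step 9
Reactants: 12 6-ethenyl-2,3-dimethyl-4-(triisopropylsilyloxy)phenol; 15 methyl (2E,6E,10E,14E)-3,7,11,15-tetramethyl-16-oxohexadeca-2,6,10,14-tetraen-1-yl carbonate
Product: 16 (2E,6E,10E,14R)-14-[6-ethenyl-2,3-dimethyl-4-(triisopropylsilyloxy)phenoxy]-2,6,10,14-tetramethylhexadeca-2,6,10,15-tetraenal
Conditions: Pd2(dba)3·CHCl3 (2 mol %), (R,R)-DACH-phenyl Trost ligand (6 mol %), CH2Cl2, rt
Reagents that add atoms: none
Why: Palladium-catalysed asymmetric allylic alkylation with a phenol (Trost AAA): ionisation of the carbonate by zerovalent palladium gives a 1,1-disubstituted π-allyl complex that the phenoxide should attack at the more substituted terminus inside the chiral pocket of the ligand, setting the tertiary ether carbon as (R) under ligand control while enal and styrene stay inert.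

Step 10
Reactants: 16 (2E,6E,10E,14R)-14-[6-ethenyl-2,3-dimethyl-4-(triisopropylsilyloxy)phenoxy]-2,6,10,14-tetramethylhexadeca-2,6,10,15-tetraenal
Product: 17 (2E,6E,10E)-2,6,10-trimethyl-13-[(2R)-2,7,8-trimethyl-6-(triisopropylsilyloxy)-2H-chromen-2-yl]trideca-2,6,10-trienal
Conditions: second-generation Grubbs catalyst RuCl2(=CHPh)(H2IMes)(PCy3) (5 mol %), CH2Cl2 (0.005 M), 40 °C
Reagents that add atoms: none
Why: Ring-closing metathesis between the two monosubstituted olefins (styrene and the vinyl group on the quaternary carbon) should close the six-membered pyran ring as the cis C3=C4 olefin with loss of ethene, the trisubstituted chain olefins and the electron-poor enal reacting far more slowly and C2 not being touched.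

Step 11
Reactants: 17 (2E,6E,10E)-2,6,10-trimethyl-13-[(2R)-2,7,8-trimethyl-6-(triisopropylsilyloxy)-2H-chromen-2-yl]trideca-2,6,10-trienal
Product: 18 triisopropyl{[(2R)-2,7,8-trimethyl-2-[(3E,7E,11E)-4,8,12-trimethyltetradeca-3,7,11,13-tetraen-1-yl]-2H-chromen-6-yl]oxy}silane
Conditions: Ph3PCH3Br, n-BuLi, THF, 0 °C; then 17, −78 → 0 °C
Reagents that add atoms: methyltriphenylphosphonium bromide, C[P+](c1ccccc1)(c1ccccc1)c1ccccc1.[Br-]
Why: Wittig methylenation of the non-enolisable α-methyl enal should give the terminal (E)-2-methyl-1,3-diene without change of olefin geometry or loss of the aryl silyl ether.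

Step 12
Reactants: 18 triisopropyl{[(2R)-2,7,8-trimethyl-2-[(3E,7E,11E)-4,8,12-trimethyltetradeca-3,7,11,13-tetraen-1-yl]-2H-chromen-6-yl]oxy}silane; 8 (1E,5E,9E,13E)-1-iodo-2,6,10,14,18-pentamethylnonadeca-1,5,9,13,17-pentaene
Product: 20 O-triisopropylsilyl plastochromenol-8, via B-alkyl-9-BBN borane 19 (not isolated)
Conditions: 9-BBN-H (1.3 equiv), THF, 0 °C → rt; then 8, PdCl2(dppf)·CH2Cl2 (5 mol %), AsPh3 (10 mol %), Cs2CO3 (3 M aq.), DMF/THF, rt, degassed
Reagents that add atoms: 9-borabicyclo[3.3.1]nonane (9-BBN-H), B1C2CCCC1CCC2 (boron and bicycle stay only in intermediate 19; product 20 keeps one hydrogen from it)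
Why: The B–H bond of 9-BBN adds syn through a four-centre transition state across the terminal C13′=C14′ bond with boron on C14′, after which zerovalent palladium inserts into the C–I bond of 8, the hydroxyborate transfers its primary alkyl group and reductive elimination forms C14′–C15′. The closest known reaction type is the hydroboration of terminal 1,3-dienes to homoallylic 9-BBN boranes followed by B-alkyl Suzuki–Miyaura coupling with (E)-2-methyl-1-iodoalkenes. No ring is closed and no stereocentre is made; the (E) geometry of C15′=C16′ from step 3 should be carried through because oxidative addition and reductive elimination proceed with retention at the sp2 carbon. The step needs hydroboration of one of five C=C bonds in 18, which the steric demand of 9-BBN should secure: the vinyl group is the only monosubstituted olefin, the chain olefins are trisubstituted and the cis C3=C4 bond is shielded by quaternary C2. The wide bite angle of dppf should make reductive elimination faster than β-hydride elimination of the alkylpalladium species. Neither fragment carries a carbonyl or acidic hydrogen, and the TIPS ether keeps the phenol out of the basic coupling medium.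

Step 13
Reactants: 20 O-triisopropylsilyl plastochromenol-8
Product: 21 plastochromenol-8
Conditions: TBAF, AcOH, THF, 0 °C, argon, light excluded
Reagents that add atoms: none
Why: Fluoride cleavage of the aryl silyl ether buffered with AcOH should free the phenol without oxidation of the phenoxide or photochemical ring-opening of the 2H-chromene, so the C2 configuration is kept.

**Compound list**

1 | (2E,6E,10E)-geranylgeraniol | CC(C)=CCC/C(C)=C/CC/C(C)=C/CC/C(C)=C/CO | starting material
2 | (2E,6E,10E)-geranylgeranyl bromide | CC(C)=CCC/C(C)=C/CC/C(C)=C/CC/C(C)=C/CBr | intermediate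
3 | 1-(trimethylsilyl)propyne | CC#C[Si](C)(C)C | starting material
4 | 3-lithio-1-(trimethylsilyl)propyne | [Li]CC#C[Si](C)(C)C | intermediate
5 | trimethyl[(5E,9E,13E)-6,10,14,18-tetramethylnonadeca-5,9,13,17-tetraen-1-yn-1-yl]silane | CC(C)=CCC/C(C)=C/CC/C(C)=C/CC/C(C)=C/CCC#C[Si](C)(C)C | intermediate
6 | (5E,9E,13E)-6,10,14,18-tetramethylnonadeca-5,9,13,17-tetraen-1-yne | CC(C)=CCC/C(C)=C/CC/C(C)=C/CC/C(C)=C/CCC#C | intermediate
7 | dimethyl[(1E,5E,9E,13E)-2,6,10,14,18-pentamethylnonadeca-1,5,9,13,17-pentaen-1-yl]alane | CC(C)=CCC/C(C)=C/CC/C(C)=C/CC/C(C)=C/CC/C(C)=C/[Al](C)C | intermediate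
8 | (1E,5E,9E,13E)-1-iodo-2,6,10,14,18-pentamethylnonadeca-1,5,9,13,17-pentaene | CC(C)=CCC/C(C)=C/CC/C(C)=C/CC/C(C)=C/CC/C(C)=C/I | intermediate
9 | 2,3-dimethylhydroquinone | Cc1c(C)c(O)ccc1O | starting material
10 | 2,3-dimethyl-4-(triisopropylsilyloxy)phenol | Cc1c(C)c(O[Si](C(C)C)(C(C)C)C(C)C)ccc1O | intermediate
11 | 2-hydroxy-3,4-dimethyl-5-(triisopropylsilyloxy)benzaldehyde | Cc1c(C)c(O[Si](C(C)C)(C(C)C)C(C)C)cc(C=O)c1O | intermediate
12 | 6-ethenyl-2,3-dimethyl-4-(triisopropylsilyloxy)phenol | Cc1c(C)c(O[Si](C(C)C)(C(C)C)C(C)C)cc(C=C)c1O | intermediate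
13 | (2E,6E,10E)-geranylgeranyl methyl carbonate | CC(C)=CCC/C(C)=C/CC/C(C)=C/CC/C(C)=C/COC(=O)OC | intermediate
14 | methyl (2E,6E,10E,14E)-16-hydroxy-3,7,11,15-tetramethylhexadeca-2,6,10,14-tetraen-1-yl carbonate | OC/C(C)=C/CC/C(C)=C/CC/C(C)=C/CC/C(C)=C/COC(=O)OC | intermediate
15 | methyl (2E,6E,10E,14E)-3,7,11,15-tetramethyl-16-oxohexadeca-2,6,10,14-tetraen-1-yl carbonate | O=C/C(C)=C/CC/C(C)=C/CC/C(C)=C/CC/C(C)=C/COC(=O)OC | intermediate
16 | (2E,6E,10E,14R)-14-[6-ethenyl-2,3-dimethyl-4-(triisopropylsilyloxy)phenoxy]-2,6,10,14-tetramethylhexadeca-2,6,10,15-tetraenal | O=C/C(C)=C/CC/C(C)=C/CC/C(C)=C/CC[C@](C)(C=C)Oc1c(C=C)cc(O[Si](C(C)C)(C(C)C)C(C)C)c(C)c1C | intermediate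
17 | (2E,6E,10E)-2,6,10-trimethyl-13-[(2R)-2,7,8-trimethyl-6-(triisopropylsilyloxy)-2H-chromen-2-yl]trideca-2,6,10-trienal | O=C/C(C)=C/CC/C(C)=C/CC/C(C)=C/CC[C@]1(C)C=Cc2cc(O[Si](C(C)C)(C(C)C)C(C)C)c(C)c(C)c2O1 | intermediate
18 | triisopropyl{[(2R)-2,7,8-trimethyl-2-[(3E,7E,11E)-4,8,12-trimethyltetradeca-3,7,11,13-tetraen-1-yl]-2H-chromen-6-yl]oxy}silane | C=C/C(C)=C/CC/C(C)=C/CC/C(C)=C/CC[C@]1(C)C=Cc2cc(O[Si](C(C)C)(C(C)C)C(C)C)c(C)c(C)c2O1 | intermediate
19 | 9-{(3E,7E,11E)-3,7,11-trimethyl-14-[(2R)-2,7,8-trimethyl-6-(triisopropylsilyloxy)-2H-chromen-2-yl]tetradeca-3,7,11-trien-1-yl}-9-borabicyclo[3.3.1]nonane | C1CCC2CCCC1B2CC/C(C)=C/CC/C(C)=C/CC/C(C)=C/CC[C@]1(C)C=Cc2cc(O[Si](C(C)C)(C(C)C)C(C)C)c(C)c(C)c2O1 | intermediate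
20 | O-triisopropylsilyl plastochromenol-8, triisopropyl{[(2R)-2,7,8-trimethyl-2-[(3E,7E,11E,15E,19E,23E,27E)-4,8,12,16,20,24,28,32-octamethyltritriaconta-3,7,11,15,19,23,27,31-octaen-1-yl]-2H-chromen-6-yl]oxy}silane | CC(C)=CCC/C(C)=C/CC/C(C)=C/CC/C(C)=C/CC/C(C)=C/CC/C(C)=C/CC/C(C)=C/CC/C(C)=C/CC[C@]1(C)C=Cc2cc(O[Si](C(C)C)(C(C)C)C(C)C)c(C)c(C)c2O1 | intermediate
21 | plastochromenol-8, (2R)-2,7,8-trimethyl-2-[(3E,7E,11E,15E,19E,23E,27E)-4,8,12,16,20,24,28,32-octamethyltritriaconta-3,7,11,15,19,23,27,31-octaen-1-yl]-2H-chromen-6-ol | CC(C)=CCC/C(C)=C/CC/C(C)=C/CC/C(C)=C/CC/C(C)=C/CC/C(C)=C/CC/C(C)=C/CC/C(C)=C/CC[C@]1(C)C=Cc2cc(O)c(C)c(C)c2O1 | target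

**Step count and risks**

Total steps: 13. Longest linear sequence: 8 steps (9 → 10 → 11 → 12 → 16 → 17 → 18 → 20 → 21; steps 4, 5, 6, 9, 10, 11, 12, 13).

Steps most likely to fail:

1. Step 9. The phenoxide is substituted at both ortho positions, so attack at the primary terminus of the allyl complex (linear ether) or poor facial discrimination at the tertiary terminus may erode regio- and enantioselectivity. The fallback sets out from 15 and 10 and comes back at 18, replacing ligand control by separation of enantiomers. Wittig methylenation of 15 (Ph3PCH3Br, n-BuLi, THF, −78 → 0 °C) gives the diene carbonate F1. Methanolysis (K2CO3, MeOH) gives the dienol F2, and MnO2 oxidation gives the dienal F3. Condensation of F3 with phenol 10 (PhB(OH)2, AcOH, toluene, reflux), by ortho-quinone methide formation and 6π-oxa-electrocyclisation, builds the pyran ring in one operation and gives the racemic chromene F4. Preparative HPLC on a polysaccharide chiral stationary phase then separates 18 from its (S)-enantiomer F5.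

2. Step 12. Hydroboration may lose chemoselectivity (addition to the chromene C3=C4 bond or double addition to the diene), or the borane may transmetallate slowly and protodeboronate. The fallback sets out from 18 and comes back at 20 with an isolated electrophile-derived organozinc instead of the borane. Hydrozirconation of the vinyl group with Cp2Zr(H)Cl (THF, rt) gives the alkylzirconocene chloride F6, which is not isolated. Iodinolysis (I2, 0 °C) gives the homoallylic iodide F7, which can be purified. Zinc insertion (Zn dust, LiCl, THF, 40 °C) gives the alkylzinc iodide F8, and Negishi coupling with 8 (PdCl2(dppf), THF, rt) forms the same C14′–C15′ bond.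

3. Step 8. Allylic oxidation may spread over the internal allylic positions of the four trisubstituted olefins or over-oxidise, giving low conversion to the terminal enal. The fallback sets out from 13 and comes back at 15 by degrading and rebuilding the chain end. Terminal bromohydrin formation (NBS, THF/H2O, 0 °C) gives the bromohydrin F9. Ring closure with DBU (THF) gives the terminal epoxide F10. Cleavage with HIO4·2H2O (THF/Et2O, 0 °C) gives the trisnor aldehyde F11. Wittig reaction with the stabilised ylide Ph3P=C(CH3)CHO (toluene, 90 °C) then gives the (E)-enal 15.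

**Further compounds**

F1 | step 9 | methyl (2E,6E,10E,14E)-3,7,11,15-tetramethylheptadeca-2,6,10,14,16-pentaen-1-yl carbonate | C=C/C(C)=C/CC/C(C)=C/CC/C(C)=C/CC/C(C)=C/COC(=O)OC
F2 | step 9 | (2E,6E,10E,14E)-3,7,11,15-tetramethylheptadeca-2,6,10,14,16-pentaen-1-ol | C=C/C(C)=C/CC/C(C)=C/CC/C(C)=C/CC/C(C)=C/CO
F3 | step 9 | (2E,6E,10E,14E)-3,7,11,15-tetramethylheptadeca-2,6,10,14,16-pentaenal | C=C/C(C)=C/CC/C(C)=C/CC/C(C)=C/CC/C(C)=C/C=O
F4 | step 9 | racemic triisopropyl{[2,7,8-trimethyl-2-[(3E,7E,11E)-4,8,12-trimethyltetradeca-3,7,11,13-tetraen-1-yl]-2H-chromen-6-yl]oxy}silane | C=C/C(C)=C/CC/C(C)=C/CC/C(C)=C/CCC1(C)C=Cc2cc(O[Si](C(C)C)(C(C)C)C(C)C)c(C)c(C)c2O1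
F5 | step 9 | (2S)-enantiomer of compound 18 | C=C/C(C)=C/CC/C(C)=C/CC/C(C)=C/CC[C@@]1(C)C=Cc2cc(O[Si](C(C)C)(C(C)C)C(C)C)c(C)c(C)c2O1
F6 | step 12 | chlorobis(cyclopentadienyl){(3E,7E,11E)-3,7,11-trimethyl-14-[(2R)-2,7,8-trimethyl-6-(triisopropylsilyloxy)-2H-chromen-2-yl]tetradeca-3,7,11-trien-1-yl}zirconium | C1=CC(C=C1)[Zr](Cl)(C1C=CC=C1)CC/C(C)=C/CC/C(C)=C/CC/C(C)=C/CC[C@]1(C)C=Cc2cc(O[Si](C(C)C)(C(C)C)C(C)C)c(C)c(C)c2O1
F7 | step 12 | {[(2R)-2-[(3E,7E,11E)-14-iodo-4,8,12-trimethyltetradeca-3,7,11-trien-1-yl]-2,7,8-trimethyl-2H-chromen-6-yl]oxy}triisopropylsilane | ICC/C(C)=C/CC/C(C)=C/CC/C(C)=C/CC[C@]1(C)C=Cc2cc(O[Si](C(C)C)(C(C)C)C(C)C)c(C)c(C)c2O1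
F8 | step 12 | iodo{(3E,7E,11E)-3,7,11-trimethyl-14-[(2R)-2,7,8-trimethyl-6-(triisopropylsilyloxy)-2H-chromen-2-yl]tetradeca-3,7,11-trien-1-yl}zinc | I[Zn]CC/C(C)=C/CC/C(C)=C/CC/C(C)=C/CC[C@]1(C)C=Cc2cc(O[Si](C(C)C)(C(C)C)C(C)C)c(C)c(C)c2O1
F9 | step 8 | methyl (2E,6E,10E)-14-bromo-15-hydroxy-3,7,11,15-tetramethylhexadeca-2,6,10-trien-1-yl carbonate (racemic at C14) | CC(C)(O)C(Br)CC/C(C)=C/CC/C(C)=C/CC/C(C)=C/COC(=O)OC
F10 | step 8 | methyl (2E,6E,10E)-14,15-epoxy-3,7,11,15-tetramethylhexadeca-2,6,10-trien-1-yl carbonate (racemic) | CC1(C)OC1CC/C(C)=C/CC/C(C)=C/CC/C(C)=C/COC(=O)OC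
F11 | step 8 | methyl (2E,6E,10E)-3,7,11-trimethyl-14-oxotetradeca-2,6,10-trien-1-yl carbonate | O=CCC/C(C)=C/CC/C(C)=C/CC/C(C)=C/COC(=O)OC
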